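**Falling ratios.** In the south-west run, a closed flask, substrate falls by a factor of 2.33 in the first 25.0 s, then by 4.67 between 50.0 s and 80.0 s. Per second, the south-west flask turns 0.0338 s⁻¹ of its substrate early and 0.0513 s⁻¹ late, so the share turned per second reads larger once the flask is thin in substrate. I call the late figure, the share of the substrate present that turns into target per second in a thin flask, the thin constant, a pseudo-first-order constant. It is a rough reading: the 3% carries a scatter of 2 percentage points.

| flask | substrate | remark | time |
|---|---|---|---|
| south-west | 0.14 M | run made earlier |  |
| south | 0.070 M | run made earlier |  |
| west | 0.28 M | run made earlier |  |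
| beta | 0.14 M | one stirred flow tank at steady state, fed with the mixture as stated, mean residence time 3.0 min |  |
| theta | 0.14 M | a closed flask charged with all of it at once and left for 3.0 min | 3.0 min |

- south-west (time / s: target / %, substrate / %): 25.0: 49, 43; 50.0: 82, 14; 80.0: 97, 3; 120: 101, 0
- south (time / min: target / %, substrate / %): 0.417: 64, 36; 1.33: 100, 0; 2.50: 98, 0; 4.00: 100, 0
- west (time / min: target / %, substrate / %): 0.833: 66, 30; 2.00: 97, 0; 2.50: 98, 0; 4.00: 100, 0

(readings scatter by 2 percentage points)

1. the set-up with the highest amount of target at the outlet or at the end, in percent of the substrate put in ("none" if the first two lie within 2 percentage points) (beta / theta / none)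
2. amount of target at the outlet or at the end, in percent of the substrate put in, beta
3. amount of target at the outlet or at the end, in percent of the substrate put in, theta

**Two extremes.** By the last south-west reading target stands at 101%, so I count what substrate loses as target. At the early constant I reckon that closed flask theta keeps 0.230% of its substrate after 3.0 min. At that same constant I reckon that tank beta keeps 14.1%, since at a fixed constant a stirred tank leaves one part in one plus constant times residence time.

**My reckoning.** The thin constant gives tank beta 9.76% left. That level lies inside the stretch where I read the constant, so the choice holds together. I expect 90.2% of target from beta, less than from theta.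

**The forecast.** It says 90% for beta, 99% for theta, so theta, because “The stirred tank loses out because it runs at low substrate concentration”.

**The result.** Tank beta gives 90.3% of target and closed flask theta >99.9%. Substrate stands at 0.0135 M throughout tank beta, 9.67% of the charge, so the tank's own constant by the same balance is 0.0519 s⁻¹, against my 0.0513 s⁻¹.

    substrate → target, rate k1*[substrate]/(1 + ([substrate]/sat1)) (0.113 M, k = 0.0581 s⁻¹)

**Once more.** A reading of flask theta at 50 s shows 16% of substrate. Carried forward at the thin constant, that becomes 2.00% by 1.50 min, and flask theta then holds 1.81%.

The numbers in the tables come from a simulation with constants of no real substance; the scatter is artificial.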